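The earlier runs and the new flask come from a simulation for substances that don't exist, and the scatter is random.

The amber run keeps more starting complex than the grey run, 41.5% against 0% at the last reading, and the charges fit that, since each first exchange takes one incoming ligand.

| flask | starting complex | incoming ligand | remark | time |
|---|---|---|---|---|
| amber | 0.25 M | 0.15 M | run made earlier |  |
| grey | 0.25 M | 0.43 M | run made earlier |  |
| noon | 0.25 M | 0.200 M |  | 6.0 h |
| dusk | 0.25 M | 0.500 M |  | 6.0 h |

| run | time / h | complex with two exchanged / % | starting complex / % |
|---|---|---|---|
| amber | 0.250 | 0 | 59.7 |
| amber | 0.417 | 0.7 | 51.6 |
| amber | 0.833 | 1.4 | 44.9 |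
| amber | 1.50 | 0 | 42.6 |
| amber | 3.00 | 0.6 | 41.5 |
| grey | 0.667 | 9.2 | 4.6 |
| grey | 1.33 | 19.2 | 0.4 |
| grey | 2.00 | 24.6 | 0 |
| grey | 2.50 | 29.3 | 0 |
| grey | 3.00 | 34.4 | 0 |

(readings scatter by 1 percentage point)

- in percentages every species weighs as the starting complex in it: one side product counts as two
- for leaving ligand the crystals are counted in
- as a solid, counted per litre of solution: crystals
- what may be going on: starting complex + incoming ligand -> leaving ligand + complex with one exchanged; complex with one exchanged + incoming ligand -> leaving ligand + complex with two exchanged; crystals <-> leaving ligand; starting complex + complex with two exchanged -> side product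

- which of these holds the largest part of the starting complex at the end of noon (starting complex / complex with two exchanged / complex with one exchanged)
- which of these holds the largest part of the starting complex at the end of dusk (starting complex / complex with two exchanged / complex with one exchanged)
- amount of complex with two exchanged at the end of noon, in percent of the starting complex charged

Noon's stop level, the part of the starting complex charged in excess of the incoming ligand, is 20.0%, with the ligand as limiting reagent. Amber's is 40.0%, close to its last reading.

How fast is the stop approached? Amber's gap above its stop shrinks from 20 percentage points at 0.250 h to 4.9 points at 0.833 h, a half-life of 0.290 h. Late on, the ligand decays pseudo-first-order in the excess of starting complex, and noon's excess is half of amber's, so noon's half-life is 0.581 h, and its 6.0 h holds 10.3 of them. Noon should therefore reach its stop.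

Amber's half-life gives a first constant of 23.9 M⁻¹ h⁻¹. Grey's late rise of two-exchanged complex gives a second of 1.30 M⁻¹ h⁻¹, a selectivity factor of 18.4 as read. Integrating that partition down to the stop, noon makes about 4.40% of two-exchanged complex before any loss to side product.

The weak link is treating the stop as exact. Each ligand spent on a second exchange spares one starting complex, so I reforge noon's stop to 24.4%, with 71.2% as one-exchanged complex. At dusk the ligand exceeds the starting complex, so once the first exchange is over I take one-exchanged complex and ligand both near 0.250 M, and my second-order estimate leaves 33.9% as one-exchanged complex, the rest two-exchanged.

The forecast names complex with one exchanged for noon, complex with two exchanged for dusk and 0.5% for the amount asked, holding that “Any two-exchanged complex is consumed by the remaining starting complex”. That amount is lower than my 4.40%, which is reckoned before any loss to side product.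

The flasks give complex with one exchanged at noon, complex with two exchanged at dusk, and 1.53% of two-exchanged complex at noon.

    starting complex + incoming ligand → leaving ligand + complex with one exchanged (k = 0.00610 M⁻¹ s⁻¹)
    complex with one exchanged + incoming ligand → leaving ligand + complex with two exchanged (k = 2.90 × 10⁻⁴ M⁻¹ s⁻¹)
    crystals ⇌ leaving ligand, rate k3*(cs3 - [leaving ligand]) while solid is left; crystals form when [leaving ligand] > cs3 (solubility = 0.150 M, k = 0.0700 s⁻¹)
    starting complex + complex with two exchanged → side product (k = 6.60 × 10⁻⁴ M⁻¹ s⁻¹)

Noon ends with 21.5% of starting complex against its stop level of 20.0%. What mainly holds its two-exchanged complex at 1.53% is the falling level of incoming ligand, down to 0.0056% of its charge, for the same flask with the ligand held at its charge gives 69.5%. The flask with 1.0 M of starting complex has a stop level of 80.0% and ends with 80.0% of starting complex.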